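**Retrosynthetic overview** (longipinane numbering: C1 ketone, C2=C3(Me), C4 and C11 cyclobutane methines flanking the enone bridge, C5 cyclobutane CH, C6 CMe2, C7 methacrylate carbon, C8, C9 isobutyrate carbon, C10 C(Me))
1. Endgame: O7 acylation; the C1 enone comes from a C3 ketone by MeLi addition and oxidative 1,3-transposition.
2. Key disconnection: cyclobutane bond C4–C5, closed by intramolecular α′-enolate alkylation of a cis-fused bicyclo[5.4.0]undecenone C5 tosylate (six-membered ring C1–C2–C3–C4–C10–C11 fused to seven-membered ring C5–C6–C7–C8–C9–C10–C11).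
3. Enabling feature: in the cyclobutane C4–C10–C11–C5, C4 and C11 each flank one end of the C1–C2–C3 bridge, so with the carbonyl parked at C3 the C4 carbon is an α′-enolate held 1,3-syn to C5 across the C10–C11 fusion; C6 is quaternary and H-11 is syn to the leaving group, so the C5 sulfonate has no anti β-hydrogen.
4. Six-membered ring: [4+2] of an aminosiloxy diene onto a cycloheptenone (sets C10 and C11). Seven-membered ring: ring-closing metathesis. Oxygen triad C9/C7/C5: boron aldol, Evans–Tishchenko reduction (installs the isobutyrate), hydroxyl-directed reduction.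
5. Order of ring formation: seven-membered (step 5), six-membered (step 6), four-membered (step 10).

Key step: step 10

Remark on the chemistry: the Ipc2BCl aldol of a methyl ketone has to attack the re face of methacrolein; the borane enantiomer that furnishes the drawn configuration is the one taken.

**Step 1**
Reactants: 1 3,3-dimethylpentane-2,4-dione; 2 methacrolein
Product: 4 (6R)-6-hydroxy-3,3,7-trimethyloct-7-ene-2,4-dione, via enol diisopinocampheylborinate 3 (not isolated)
Conditions: Ipc2BCl (the enantiomer chosen to give (6R)-4), Et3N, Et2O, 0 °C; then 2, −78 to −20 °C; H2O2, MeOH, pH 7 buffer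
Reagents that add atoms: none
Why: Diisopinocampheylboron-mediated asymmetric aldol reaction, in which only an acetyl methyl can enolise (the central carbon is quaternary) and the isopinocampheyl ligands select the aldehyde face in the cyclic transition state, which should set C9 as R.

**Step 2**
Reactants: 4 (6R)-6-hydroxy-3,3,7-trimethyloct-7-ene-2,4-dione; 5 isobutyraldehyde
Product: 7 (3R,5R)-5-hydroxy-2,6,6-trimethyl-7-oxooct-1-en-3-yl 2-methylpropanoate, via samarium-bound hemiacetal 6 (not isolated)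
Conditions: 5 (6 equiv), SmI2 (0.3 equiv), THF, −10 °C
Reagents that add atoms: none
Why: Evans–Tishchenko reduction, in which the hemiacetal on O9 delivers hydride intramolecularly to the C7 ketone through a chair-like bicyclic transition state, giving the 1,3-anti alcohol at C7 and leaving the isobutyrate on O9, while the C5 ketone has no β-hydroxyl and should stay untouched.

**Step 3**
Reactants: 7 (3R,5R)-5-hydroxy-2,6,6-trimethyl-7-oxooct-1-en-3-yl 2-methylpropanoate
Product: 8 (3R,5R)-2,6,6-trimethyl-7-oxo-5-[(triethylsilyl)oxy]oct-1-en-3-yl 2-methylpropanoate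
Conditions: Et3SiOTf, 2,6-lutidine, CH2Cl2, −78 °C
Reagents that add atoms: triethylsilyl triflate, CC[Si](CC)(CC)OS(=O)(=O)C(F)(F)F
Why: Silyl ether formation with a silyl triflate, which caps the hindered C7 hydroxyl before base is used so that neither retro-aldol cleavage nor acyl migration from O9 can occur.

**Step 4**
Reactants: 8 (3R,5R)-2,6,6-trimethyl-7-oxo-5-[(triethylsilyl)oxy]oct-1-en-3-yl 2-methylpropanoate
Product: 12 (3R,5R)-2,6,6-trimethyl-7-oxo-5-[(triethylsilyl)oxy]nona-1,8-dien-3-yl 2-methylpropanoate, via lithium enolate 9 (not isolated), via Mannich base 10 (not isolated), via methiodide 11 (not isolated)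
Conditions: LiN(SiMe3)2, THF, −78 °C; Eschenmoser's salt (CH2=NMe2 I), −78 °C to rt; MeI, CH2Cl2; DBU
Reagents that add atoms: Eschenmoser's salt, C=[N+](C)C.[I-]
Why: Mannich α-methylenation followed by quaternisation and elimination, regiospecific because the methyl group is the only enolisable position of the ketone (the other α-carbon is quaternary), and it creates no stereocentre.

**Step 5**
Reactants: 12 (3R,5R)-2,6,6-trimethyl-7-oxo-5-[(triethylsilyl)oxy]nona-1,8-dien-3-yl 2-methylpropanoate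
Product: 13 (1R,6R)-2,5,5-trimethyl-4-oxo-6-[(triethylsilyl)oxy]cyclohept-2-en-1-yl 2-methylpropanoate
Conditions: second-generation Grubbs catalyst RuCl2(=CHPh)(H2IMes)(PCy3) (5 mol%), CH2Cl2 (3 mM), 40 °C
Reagents that add atoms: none
Why: Ring-closing metathesis of the vinyl ketone onto the isopropenyl group, helped by the gem-dimethyl group, should give the trisubstituted cycloheptenone, whose ring enforces the cis C10=C11 geometry.

**Step 6**
Reactants: 13 (1R,6R)-2,5,5-trimethyl-4-oxo-6-[(triethylsilyl)oxy]cyclohept-2-en-1-yl 2-methylpropanoate; 14 (E)-1-(dimethylamino)-3-[(tert-butyldimethylsilyl)oxy]buta-1,3-diene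
Product: 16 (1R,2R,4R,7S)-4-hydroxy-1,5,5-trimethyl-6,10-dioxobicyclo[5.4.0]undec-8-en-2-yl 2-methylpropanoate, via cycloadduct 15 (not isolated)
Conditions: 14 (3 equiv), toluene, 100 °C, sealed tube; then HF (aq), MeCN, 0 °C to rt
Reagents that add atoms: none
Why: Diels–Alder reaction of the aminosiloxy diene, whose nucleophilic CH2 terminus bonds to the enone β-carbon C10 on the face anti to the allylic O9 acyloxy group, so the suprafacial addition should set the C10 quaternary centre and C11 with a cis ring fusion; HF then unmasks the C3 enone by loss of dimethylamine and removes the triethylsilyl group, and the epimerisable γ-acyl enone 16 is carried on at once.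

**Step 7**
Reactants: 16 (1R,2R,4R,7S)-4-hydroxy-1,5,5-trimethyl-6,10-dioxobicyclo[5.4.0]undec-8-en-2-yl 2-methylpropanoate
Product: 17 (1R,2R,4R,6R,7S)-4,6-dihydroxy-1,5,5-trimethyl-10-oxobicyclo[5.4.0]undec-8-en-2-yl 2-methylpropanoate
Conditions: Me4NBH(OAc)3, MeCN/AcOH, −30 °C
Reagents that add atoms: none
Why: Evans–Saksena hydroxyl-directed reduction, in which boron bound to the C7 hydroxyl delivers hydride to the same face of the C5 ketone and should give the 5,7-anti carbinol (leaving group on the face opposite C4), while the C3 enone has no hydroxyl to bind the reagent.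

**Step 8**
Reactants: 17 (1R,2R,4R,6R,7S)-4,6-dihydroxy-1,5,5-trimethyl-10-oxobicyclo[5.4.0]undec-8-en-2-yl 2-methylpropanoate
Product: 18 (1R,2R,4R,6R,7S)-4-[(tert-butyldimethylsilyl)oxy]-6-hydroxy-1,5,5-trimethyl-10-oxobicyclo[5.4.0]undec-8-en-2-yl 2-methylpropanoate
Conditions: tBuMe2SiOTf (1.05 equiv), 2,6-lutidine, CH2Cl2, −78 °C
Reagents that add atoms: tert-butyldimethylsilyl triflate, CC(C)(C)[Si](C)(C)OS(=O)(=O)C(F)(F)F
Why: Site-selective silylation, expected at the C7 hydroxyl because it is flanked by a CH2 group whereas the C5 hydroxyl sits between the CMe2 carbon and the ring-fusion methine.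

**Step 9**
Reactants: 18 (1R,2R,4R,6R,7S)-4-[(tert-butyldimethylsilyl)oxy]-6-hydroxy-1,5,5-trimethyl-10-oxobicyclo[5.4.0]undec-8-en-2-yl 2-methylpropanoate
Product: 19 (1R,2R,4R,6R,7S)-4-[(tert-butyldimethylsilyl)oxy]-1,5,5-trimethyl-6-[(4-methylbenzenesulfonyl)oxy]-10-oxobicyclo[5.4.0]undec-8-en-2-yl 2-methylpropanoate
Conditions: TsCl, Et3N, 1-methylimidazole (0.2 equiv), CH2Cl2, 0 °C to rt
Reagents that add atoms: 4-toluenesulfonyl chloride, Cc1ccc(cc1)S(Cl)(=O)=O
Why: Sulfonylation of the secondary alcohol under nucleophilic catalysis, which proceeds with retention at C5 and turns the directed-reduction product into the leaving group.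

**Step 10**
Reactants: 19 (1R,2R,4R,6R,7S)-4-[(tert-butyldimethylsilyl)oxy]-1,5,5-trimethyl-6-[(4-methylbenzenesulfonyl)oxy]-10-oxobicyclo[5.4.0]undec-8-en-2-yl 2-methylpropanoate
Product: 21 (1R,2S,3R,5R,7R,8S)-5-[(tert-butyldimethylsilyl)oxy]-2,6,6-trimethyl-9-oxotricyclo[5.4.0.0(2,8)]undec-10-en-3-yl 2-methylpropanoate, via lithium enolate 20 (not isolated)
Conditions: LiN(SiMe3)2 (1.2 equiv), THF, −78 °C (inverse addition); DMPU, −78 °C to rt
Reagents that add atoms: none
Why: Kinetic deprotonation of the cross-conjugated enone at C4 (the only α′ position, C2 being vinylic) gives lithium enolate 20, whose C4 terminus displaces the C5 tosylate from the rear in an intramolecular SN2 reaction across the C10–C11 ring fusion. The closest known reaction type is the intramolecular alkylation of a ketone enolate by a 1,3-disposed secondary sulfonate, an established way to close the cyclobutane of bicyclo[3.1.1]heptan-2-ones and of tricyclo[4.4.0.0(2,7)]decanones, including at carbons next to a quaternary centre. The four-membered ring C4–C10–C11–C5 closes in the 4-exo-tet (enolexo) mode, and the same bond completes transannularly the six-membered ring C1–C2–C3–C4–C5–C11 and the seven-membered ring C4–C5–C6–C7–C8–C9–C10. C5 is set by inversion of the tosylate that step 7 placed anti to O7, and C4 by the cis-fused bicycle, in which the enolate carbon is attached to C10 on the face opposite O9 and can bond to C5 only on that face. The step needs C- over O-alkylation and substitution over loss of the sulfonate: the enolate oxygen could reach C5 only through a boat-shaped bridged array, C6 is quaternary, H-11 is syn to the leaving group, and low-temperature inverse addition keeps the enolate from equilibrating to the extended dienolate that would expel the tosylate. The product cannot enolise further because C4 and C11 have become bridgeheads.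

**Step 11**
Reactants: 21 (1R,2S,3R,5R,7R,8S)-5-[(tert-butyldimethylsilyl)oxy]-2,6,6-trimethyl-9-oxotricyclo[5.4.0.0(2,8)]undec-10-en-3-yl 2-methylpropanoate
Product: 22 5-[(tert-butyldimethylsilyl)oxy]-9-hydroxy-2,6,6,9-tetramethyltricyclo[5.4.0.0(2,8)]undec-10-en-3-yl 2-methylpropanoate (carbinol centre C3 in longipinane numbering not controlled, other centres as in 21)
Conditions: MeLi, CeCl3, THF, −78 °C
Reagents that add atoms: methyllithium, [Li]C
Why: Organocerium 1,2-addition to the enone carbonyl, which is non-basic and carbonyl-selective so that the hindered isobutyrate should survive at −78 °C, and whose new carbinol centre is erased in the next step.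

**Step 12**
Reactants: 22 5-[(tert-butyldimethylsilyl)oxy]-9-hydroxy-2,6,6,9-tetramethyltricyclo[5.4.0.0(2,8)]undec-10-en-3-yl 2-methylpropanoate
Product: 25 (1R,2R,3R,5R,7S,8R)-5-[(tert-butyldimethylsilyl)oxy]-2,6,6,9-tetramethyl-11-oxotricyclo[5.4.0.0(2,8)]undec-9-en-3-yl 2-methylpropanoate, via tertiary chlorochromate ester 23 (not isolated), via transposed chlorochromate ester 24 (not isolated)
Conditions: pyridinium chlorochromate (C5H5NH)[CrO3Cl], 4 Å molecular sieves, CH2Cl2, rt
Reagents that add atoms: pyridinium chlorochromate, [O-][Cr](=O)(=O)Cl.c1cc[nH+]cc1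
Why: Dauben–Babler oxidative 1,3-transposition, in which the tertiary allylic chromate ester undergoes a [3,3] shift and the secondary ester is oxidised, moving the carbonyl to C1 and leaving the C2=C3(Me) alkene of the target enone without touching a stereocentre.

**Step 13**
Reactants: 25 (1R,2R,3R,5R,7S,8R)-5-[(tert-butyldimethylsilyl)oxy]-2,6,6,9-tetramethyl-11-oxotricyclo[5.4.0.0(2,8)]undec-9-en-3-yl 2-methylpropanoate
Product: 26 (1R,2R,3R,5R,7S,8R)-5-hydroxy-2,6,6,9-tetramethyl-11-oxotricyclo[5.4.0.0(2,8)]undec-9-en-3-yl 2-methylpropanoate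
Conditions: HF·pyridine, THF, 0 °C to rt
Reagents that add atoms: none
Why: Fluoride-mediated desilylation under mildly acidic conditions, where the trans-1,3 relation of O7 and O9 on the ring should prevent migration of the isobutyrate.

**Step 14**
Reactants: 26 (1R,2R,3R,5R,7S,8R)-5-hydroxy-2,6,6,9-tetramethyl-11-oxotricyclo[5.4.0.0(2,8)]undec-9-en-3-yl 2-methylpropanoate; 27 methacryloyl chloride
Product: 28 (1R,2R,3R,5R,7S,8R)-2,6,6,9-tetramethyl-3-[(2-methylpropanoyl)oxy]-11-oxotricyclo[5.4.0.0(2,8)]undec-9-en-5-yl 2-methylprop-2-enoate (target)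
Conditions: 27, Et3N, DMAP (cat.), CH2Cl2, 0 °C to rt
Reagents that add atoms: none
Why: DMAP-catalysed acylation of the remaining secondary alcohol with retention at C7 completes the diester.

**Compound list**
1 | 3,3-dimethylpentane-2,4-dione | CC(=O)C(C)(C)C(C)=O | starting material
2 | methacrolein | CC(=C)C=O | starting material
3 | enol diisopinocampheylborinate of 1 (one enantiomer, Ipc groups drawn without their configuration) | C=C(OB(C1CC2CC(C1C)C2(C)C)C1CC2CC(C1C)C2(C)C)C(C)(C)C(C)=O | intermediate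
4 | (6R)-6-hydroxy-3,3,7-trimethyloct-7-ene-2,4-dione | CC(=O)C(C)(C)C(=O)C[C@@H](O)C(C)=C | intermediate
5 | isobutyraldehyde | CC(C)C=O | starting material
6 | hemiacetal of 4 with 5 at O9 (samarium-bound in the flask, hemiacetal carbon undefined) | CC(=O)C(C)(C)C(=O)C[C@@H](OC(O)C(C)C)C(C)=C | intermediate
7 | (3R,5R)-5-hydroxy-2,6,6-trimethyl-7-oxooct-1-en-3-yl 2-methylpropanoate | CC(=O)C(C)(C)[C@H](O)C[C@@H](OC(=O)C(C)C)C(C)=C | intermediate
8 | (3R,5R)-2,6,6-trimethyl-7-oxo-5-[(triethylsilyl)oxy]oct-1-en-3-yl 2-methylpropanoate | CC(=O)C(C)(C)[C@H](O[Si](CC)(CC)CC)C[C@@H](OC(=O)C(C)C)C(C)=C | intermediate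
9 | lithium enolate of 8 | [Li]OC(=C)C(C)(C)[C@H](O[Si](CC)(CC)CC)C[C@@H](OC(=O)C(C)C)C(C)=C | intermediate
10 | Mannich base, (3R,5R)-9-(dimethylamino)-2,6,6-trimethyl-7-oxo-5-[(triethylsilyl)oxy]non-1-en-3-yl 2-methylpropanoate | CN(C)CCC(=O)C(C)(C)[C@H](O[Si](CC)(CC)CC)C[C@@H](OC(=O)C(C)C)C(C)=C | intermediate
11 | methiodide of 10 | C[N+](C)(C)CCC(=O)C(C)(C)[C@H](O[Si](CC)(CC)CC)C[C@@H](OC(=O)C(C)C)C(C)=C.[I-] | intermediate
12 | (3R,5R)-2,6,6-trimethyl-7-oxo-5-[(triethylsilyl)oxy]nona-1,8-dien-3-yl 2-methylpropanoate | C=CC(=O)C(C)(C)[C@H](O[Si](CC)(CC)CC)C[C@@H](OC(=O)C(C)C)C(C)=C | intermediate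
13 | (1R,6R)-2,5,5-trimethyl-4-oxo-6-[(triethylsilyl)oxy]cyclohept-2-en-1-yl 2-methylpropanoate | O=C1C=C(C)[C@H](OC(=O)C(C)C)C[C@@H](O[Si](CC)(CC)CC)C1(C)C | intermediate
14 | (E)-1-(dimethylamino)-3-[(tert-butyldimethylsilyl)oxy]buta-1,3-diene | CN(C)/C=C/C(=C)O[Si](C)(C)C(C)(C)C | starting material
15 | [4+2] adduct of 13 and 14 (cis-fused amino silyl enol ether, amine-bearing carbon undefined) | CC[Si](CC)(CC)O[C@@H]1C[C@@H](OC(=O)C(C)C)[C@]2(C)CC(O[Si](C)(C)C(C)(C)C)=CC(N(C)C)[C@@H]2C(=O)C1(C)C | intermediate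
16 | (1R,2R,4R,7S)-4-hydroxy-1,5,5-trimethyl-6,10-dioxobicyclo[5.4.0]undec-8-en-2-yl 2-methylpropanoate | O[C@@H]1C[C@@H](OC(=O)C(C)C)[C@]2(C)CC(=O)C=C[C@@H]2C(=O)C1(C)C | intermediate
17 | (1R,2R,4R,6R,7S)-4,6-dihydroxy-1,5,5-trimethyl-10-oxobicyclo[5.4.0]undec-8-en-2-yl 2-methylpropanoate | O[C@@H]1C[C@@H](OC(=O)C(C)C)[C@]2(C)CC(=O)C=C[C@@H]2[C@@H](O)C1(C)C | intermediate
18 | (1R,2R,4R,6R,7S)-4-[(tert-butyldimethylsilyl)oxy]-6-hydroxy-1,5,5-trimethyl-10-oxobicyclo[5.4.0]undec-8-en-2-yl 2-methylpropanoate | CC(C)(C)[Si](C)(C)O[C@@H]1C[C@@H](OC(=O)C(C)C)[C@]2(C)CC(=O)C=C[C@@H]2[C@@H](O)C1(C)C | intermediate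
19 | (1R,2R,4R,6R,7S)-4-[(tert-butyldimethylsilyl)oxy]-1,5,5-trimethyl-6-[(4-methylbenzenesulfonyl)oxy]-10-oxobicyclo[5.4.0]undec-8-en-2-yl 2-methylpropanoate | CC(C)(C)[Si](C)(C)O[C@@H]1C[C@@H](OC(=O)C(C)C)[C@]2(C)CC(=O)C=C[C@@H]2[C@@H](OS(=O)(=O)c3ccc(C)cc3)C1(C)C | intermediate
20 | lithium α′-enolate of 19 | CC(C)(C)[Si](C)(C)O[C@@H]1C[C@@H](OC(=O)C(C)C)[C@]2(C)C=C(O[Li])C=C[C@@H]2[C@@H](OS(=O)(=O)c3ccc(C)cc3)C1(C)C | intermediate
21 | (1R,2S,3R,5R,7R,8S)-5-[(tert-butyldimethylsilyl)oxy]-2,6,6-trimethyl-9-oxotricyclo[5.4.0.0(2,8)]undec-10-en-3-yl 2-methylpropanoate | CC(C)(C)[Si](C)(C)O[C@@H]1C[C@@H](OC(=O)C(C)C)[C@@]2(C)[C@@H]3C=CC(=O)[C@H]2[C@@H]3C1(C)C | intermediate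
22 | 5-[(tert-butyldimethylsilyl)oxy]-9-hydroxy-2,6,6,9-tetramethyltricyclo[5.4.0.0(2,8)]undec-10-en-3-yl 2-methylpropanoate (carbinol centre undefined, others as in 21) | CC(C)(C)[Si](C)(C)O[C@@H]1C[C@@H](OC(=O)C(C)C)[C@@]2(C)[C@@H]3C=CC(C)(O)[C@H]2[C@@H]3C1(C)C | intermediate
23 | tertiary allylic chlorochromate ester of 22 | CC(C)(C)[Si](C)(C)O[C@@H]1C[C@@H](OC(=O)C(C)C)[C@@]2(C)[C@@H]3C=CC(C)(O[Cr](=O)(=O)Cl)[C@H]2[C@@H]3C1(C)C | intermediate
24 | [3,3]-transposed secondary allylic chlorochromate ester (C1 centre undefined) | CC(C)(C)[Si](C)(C)O[C@@H]1C[C@@H](OC(=O)C(C)C)[C@@]2(C)[C@@H]3C(O[Cr](=O)(=O)Cl)C=C(C)[C@H]2[C@@H]3C1(C)C | intermediate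
25 | (1R,2R,3R,5R,7S,8R)-5-[(tert-butyldimethylsilyl)oxy]-2,6,6,9-tetramethyl-11-oxotricyclo[5.4.0.0(2,8)]undec-9-en-3-yl 2-methylpropanoate | CC(C)(C)[Si](C)(C)O[C@@H]1C[C@@H](OC(=O)C(C)C)[C@@]2(C)[C@@H]3C(=O)C=C(C)[C@H]2[C@@H]3C1(C)C | intermediate
26 | (1R,2R,3R,5R,7S,8R)-5-hydroxy-2,6,6,9-tetramethyl-11-oxotricyclo[5.4.0.0(2,8)]undec-9-en-3-yl 2-methylpropanoate | O[C@@H]1C[C@@H](OC(=O)C(C)C)[C@@]2(C)[C@@H]3C(=O)C=C(C)[C@H]2[C@@H]3C1(C)C | intermediate
27 | methacryloyl chloride | C=C(C)C(Cl)=O | starting material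
28 | (1R,2R,3R,5R,7S,8R)-2,6,6,9-tetramethyl-3-[(2-methylpropanoyl)oxy]-11-oxotricyclo[5.4.0.0(2,8)]undec-9-en-5-yl 2-methylprop-2-enoate | C=C(C)C(=O)O[C@@H]1C[C@@H](OC(=O)C(C)C)[C@@]2(C)[C@@H]3C(=O)C=C(C)[C@H]2[C@@H]3C1(C)C | target

**Totals:** 14 steps; longest linear sequence 14 steps (from 1).

**Steps most likely to fail**

Step 6. The β,β-disubstituted enone with an α′-quaternary carbon may be too poor a dienophile, so the diene decomposes before it adds, or the addition may show poor facial selectivity.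

Step 10. The ring closure may lose to O-alkylation, to proton transfer giving the extended dienolate that expels the sulfonate, to acyl transfer from O9, or it may simply be too slow at the hindered carbon. The fallback sets out from 19 and uses an aza-enolate instead of the enolate. Condensation with 1,1-dimethylhydrazine (AcOH cat., EtOH) gives the N,N-dimethylhydrazone F1. Its α′-lithio derivative (LiN(iPr)2, THF, −78 to 0 °C) is more nucleophilic and cannot O-alkylate, and should close the same C4–C5 bond to give the tricyclic hydrazone F2. Buffered aqueous CuCl2 hydrolysis comes back to the route at 21.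

Step 12. The tertiary allylic chromate may ionise instead of rearranging, which would open or rearrange the pinene-type cyclobutane. The fallback sets out from 21 and uses chemistry known for pinane ketones. Hydrogenation (H2, Pd/C, EtOAc) gives the saturated ketone F3. KN(SiMe3)2 and PhNTf2 give the enol triflate F4, regiospecifically because C4 is a bridgehead. Iron-catalysed methylation (MeMgBr, Fe(acac)3, THF/NMP, −30 °C) gives the trisubstituted alkene F5. Allylic oxidation of the ring CH2 at C1 (CrO3·3,5-dimethylpyrazole, CH2Cl2, −20 °C), the site preferred in α-pinene-type alkenes, comes back to the route at 25.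

**Further compounds**
F1 | step 10 | N,N-dimethylhydrazone of 19 | CC(C)(C)[Si](C)(C)O[C@@H]1C[C@@H](OC(=O)C(C)C)[C@]2(C)CC(=NN(C)C)C=C[C@@H]2[C@@H](OS(=O)(=O)c3ccc(C)cc3)C1(C)C
F2 | step 10 | N,N-dimethylhydrazone of 21 | CC(C)(C)[Si](C)(C)O[C@@H]1C[C@@H](OC(=O)C(C)C)[C@@]2(C)[C@@H]3C=CC(=NN(C)C)[C@H]2[C@@H]3C1(C)C
F3 | step 12 | 10,11-dihydro derivative of 21 (saturated C3 ketone) | CC(C)(C)[Si](C)(C)O[C@@H]1C[C@@H](OC(=O)C(C)C)[C@@]2(C)[C@@H]3CCC(=O)[C@H]2[C@@H]3C1(C)C
F4 | step 12 | enol triflate of F3 | CC(C)(C)[Si](C)(C)O[C@@H]1C[C@@H](OC(=O)C(C)C)[C@@]2(C)[C@@H]3CC=C(OS(=O)(=O)C(F)(F)F)[C@H]2[C@@H]3C1(C)C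
F5 | step 12 | 7-O-tert-butyldimethylsilyl-9-O-isobutyryl-longipin-2-ene (1-deoxo analogue of 25) | CC(C)(C)[Si](C)(C)O[C@@H]1C[C@@H](OC(=O)C(C)C)[C@@]2(C)[C@@H]3CC=C(C)[C@H]2[C@@H]3C1(C)C
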